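## The problem

The target, (2S)-5,7,4'-trihydroxy-6,8,3'-triprenylflavanone (15; prenyl = 3-methylbut-2-enyl, flavonoid numbering), is a chroman-4-one. Its fully substituted phloroglucinol ring A (hydroxyls at C5 and C7, prenyl groups at C6 and C8) is fused through C4a–C8a to the dihydropyranone ring C, which carries the 4-hydroxy-3-prenylphenyl ring B at C2. C2 is the only stereocentre, and nothing else in the molecule can direct it, so its (S) configuration has to come from a catalyst or a chiral building block. C2 is also fragile. Base opens the β-aryloxy ketone to the 2'-hydroxychalcone by retro-oxa-Michael reaction, and the 4'-hydroxyl helps the C2–O1 bond to ionise in acid, so once the ketone exists the molecule should meet neither. Each of the three prenyl groups sits ortho to a phenol. Strong acid would close them to dimethylchromans and quinone oxidants to chromenes, hydrogenation and epoxidising reagents are excluded, and the free electron-rich phenols do not tolerate strong oxidants. The two prenyl groups of ring A pose no regiochemical problem if they are introduced while ring A is still mirror-symmetric, as in a 2,4,6-trioxygenated benzaldehyde with two equivalent free ring positions. The feature that opens the key step lies in ring C. The bonds O1–C2 and C3–C4 flank the two-carbon unit C2–C3, which is the vinyl group of 2-prenyl-4-vinylphenol. O1, C8a, C4a and C4 are the heterodiene of an ortho-quinone methide derived from a salicylaldehyde, and ring A has equivalent hydroxyls on both sides of C4a, so either can become O1 while the other ends as the C5 hydroxyl. An alkoxy group on the methide carbon brings C4 in at the alcohol oxidation level; the temporary C4 stereocentre is later flattened to the carbonyl, so only C2 needs absolute control.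

## Retrosynthesis

The last operation is chosen to be the cleavage of three O–Si bonds, leading from 15 back to the tris-silyl flavanone 14. The phenols have to be masked while C4 is oxidised, and silyl ethers are the one common group that leaves under buffered fluoride, without the acid that threatens the prenyl groups or the base that threatens C2. The forward step must keep phenoxide concentration low.

The carbonyl of 14 is traced to the secondary alcohol 13 and that to the C4 methyl ether 12. No skeletal bond is cut; the C4 oxidation level is only adjusted. The alternative of oxidising the methyl ether directly by hydride abstraction would expose three benzylic-allylic prenyl methylenes to the same reagent. The solvolytic exchange uses instead the acetal-like lability of a benzylic ether flanked by the ring A oxygens. The forward reactions need only weak acid in wet solvent and a neutral hypervalent iodine oxidation.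

Compound 12 is the bis-silyl ether of the diol 11, by cutting the O–Si bonds at O5 and O4'. This detour is accepted because the key step needs both hydroxyls free as hydrogen-bond donors, whereas the solvolysis and the oxidation need them masked.

The key disconnection cuts O1–C2 and C3–C4 of 11 at once. It gives the salicylaldehyde 4, the styrene 7 and trimethyl orthoformate 8, which supplies the methoxy group and turns the aldehyde carbon into the methide carbon.
- Against the neighbouring cuts: cutting O1–C2 alone leads to a chalcone whose oxa-Michael closure is reversible and has no dependable enantioselective form for unactivated substrates. Cutting C2–aryl would require conjugate arylation of a heavily substituted chromone.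
- Simplification: the double cut divides a 37-carbon adduct into fragments of 23 and 13 carbons, closes ring C and sets C2, and delivers C4 one oxidation below the target.
- Demands on the forward reaction: a chiral BINOL-derived phosphoric acid must generate the methoxy ortho-quinone methide and choose the face of the styrene. Regiochemistry follows from polarity, and site selectivity on ring A is not an issue because 4 is mirror-symmetric.

Aldehyde 4 is simplified by cutting the O–Si bond at the para oxygen to give triol 3, and then the two ring–prenyl bonds to give 2,4,6-trihydroxybenzaldehyde 1 and prenyl bromide 2. The para hydroxyl is masked so that ionisation of the acetal has to pass through the ortho-quinone methide and not the para isomer. Both C-alkylations occur at equivalent positions, so only their number has to be controlled.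

Styrene 7 is cut at the vinyl C=C bond to aldehyde 6 (Wittig methylenation) and 6 at its ring–prenyl bond to 4-hydroxybenzaldehyde 5 and 2. The para position of 5 is blocked by the formyl group, so C-prenylation can only go ortho.

## Roads not taken

Alternative 1: Ring A is built last by a Danheiser benzannulation, cutting C8–C8a, C7–C8, C5–C6 and C4a–C5.
- Forward step: irradiation of the diazo ketone A2, an (S)-2-aryl-2,3-dihydropyran-4-one carrying the diazoacyl chain at C6, should trigger a Wolff shift to a vinylketene. This adds the prenyl siloxyalkyne A3, and electrocyclic opening and closure give the flavanone A1 with a free C5 hydroxyl.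
- Merits: every substituent of ring A is placed by construction, so no C-prenylation of a phloroglucinol is needed. The ketone is present from the start, and C2 can be set beforehand by an established asymmetric hetero-Diels-Alder construction of the dihydropyranone. Only two silyl ethers remain to be removed.
- Weak points: A2 and A3 each need several steps. The ketene is disubstituted at its terminus and therefore hindered. The irradiation meets an enone next to trisubstituted alkenes, which invites (2+2) photocycloaddition. The thermal electrocyclic stage heats a β-aryloxy ketone whose C2 could open.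
- Comparison: this road is clearly better in regiochemical certainty and in the reliability of its stereocontrol. The chosen plan sets against it roughly half the step count, a cheap symmetric ring A and a key step run at ambient temperature without light. The price is a key step whose enantioselective form is unproven.

Alternative 2: Ring C is closed by an aryne annulation, cutting O1–C8a and C4–C4a.
- Forward step: fluoride releases the C4a–C8a aryne from the silylaryl triflate A5. The alkoxide of the (S)-β-hydroxy ester A6 adds at C8a, and the aryl anion at C4a attacks the ester to give the tris(methoxymethyl) flavanone A4.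
- Merits: the C2 stereocentre comes from asymmetric hydrogenation of a β-keto ester and is not touched in the key step, which is stereochemically more secure than the chosen plan. The ketone is formed directly.
- Weak points: A5 is a hexasubstituted benzene that is long to prepare. The alkoxide must add next to a prenyl group, which can itself undergo an ene reaction with the aryne. A secondary benzylic alkoxide is a sluggish aryne partner, so protonation of the aryl anion before acylation and base-induced elimination of A6 to a cinnamate compete. Three methoxymethyl ethers must finally be removed with protic acid beside ortho-prenyl phenols.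
- Comparison: stereocontrol is stronger here, but the aryne precursor and the acidic end-game cost more steps and more risk to the prenyl groups than the silyl-based end-game of the chosen plan.

Alternative 3: Only C4–C4a is cut, with the aryl ether made first.
- Forward step: the (S)-3-aryl-3-aryloxypropanoic acid A8, activated as a mixed anhydride with trifluoroacetic anhydride, should acylate the only free position of ring A and give the flavanone A7.
- Merits: intramolecular Friedel-Crafts acylation to a chromanone is the best precedented ring closure of all four plans, and its regiochemistry is trivial. The configuration can come from an asymmetric ketone reduction followed by Mitsunobu inversion.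
- Weak points: the ether is formed at a benzylic carbinol bearing an oxygenated aryl group, so it can ionise and lose configuration. The two equivalent hydroxyls of the ring A phenol have to be differentiated statistically. The trifluoroacetic acid medium is the harshest any of the plans applies to three trisubstituted alkenes, two aryl silyl ethers and an ionisable benzylic aryl ether, and A8 can eliminate to a cinnamic acid.
- Comparison: its key step is known chemistry, whereas that of the chosen plan is not. The chosen plan answers with a far weaker acid, fewer steps and a C2 centre that is formed in the same step that closes the ring, not carried through two steps that can erode it.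

Key step: step 5

Assumption: the sense of induction of the phosphoric acid cannot be predicted with confidence, so the (R)-acid is written and its antipode would be used if the (2R) adduct proves to be favoured.

## Route

Step 1
Reactants: 1 2,4,6-trihydroxybenzaldehyde, 2 prenyl bromide
Product: 3 2,4,6-trihydroxy-3,5-bis(3-methylbut-2-enyl)benzaldehyde
Conditions: 2 (2.2 equiv), 10% aq KOH, 0 °C → rt
Reagents that add atoms: none
Why: Direct C-alkylation of the phloroglucinol polyanion in water, where solvation of the phenoxide oxygens favours attack through the ring carbons; C3 and C5 are equivalent, so only the degree of alkylation has to be steered by stoichiometry and temperature.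

Step 2
Reactants: 3 2,4,6-trihydroxy-3,5-bis(3-methylbut-2-enyl)benzaldehyde
Product: 4 4-(tert-butyldimethylsilyloxy)-2,6-dihydroxy-3,5-bis(3-methylbut-2-enyl)benzaldehyde
Conditions: TBSCl (1.05 equiv), imidazole, DMF, 0 °C
Reagents that add atoms: tert-butyldimethylsilyl chloride, CC(C)(C)[Si](C)(C)Cl
Why: Selective silylation of the most acidic phenol; the hydroxyl para to the formyl group is the vinylogous acid and is not hydrogen-bonded to the aldehyde, whereas the two ortho hydroxyls are chelated, so one equivalent of silyl chloride should go to O4 despite its two prenyl neighbours.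

Step 3
Reactants: 5 4-hydroxybenzaldehyde, 2 prenyl bromide
Product: 6 4-hydroxy-3-(3-methylbut-2-enyl)benzaldehyde
Conditions: 2 (1.1 equiv), 10% aq KOH, rt
Reagents that add atoms: none
Why: Phenolate C-alkylation in water; the para position is blocked by the formyl group, so C-prenylation can only occur ortho, and the O-prenyl ether formed alongside is removed by chromatography.

Step 4
Reactants: 6 4-hydroxy-3-(3-methylbut-2-enyl)benzaldehyde
Product: 7 2-(3-methylbut-2-enyl)-4-vinylphenol
Conditions: Ph3PCH3Br (2.5 equiv), KOtBu (2.4 equiv), THF, 0 °C → rt
Reagents that add atoms: methyltriphenylphosphonium bromide, C[P+](c1ccccc1)(c1ccccc1)c1ccccc1.[Br-]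
Why: Wittig methylenation; one extra equivalent of ylide covers the phenol, and the unstabilised ylide still adds to the phenoxide aldehyde; the styrene is kept cold with a trace of radical inhibitor and used promptly to forestall polymerisation.

Step 5
Reactants: 4 4-(tert-butyldimethylsilyloxy)-2,6-dihydroxy-3,5-bis(3-methylbut-2-enyl)benzaldehyde, 7 2-(3-methylbut-2-enyl)-4-vinylphenol, 8 trimethyl orthoformate
Product: 11 (2S,4S)-7-(tert-butyldimethylsilyloxy)-4-methoxy-6,8,3'-triprenylflavan-5,4'-diol, via dimethyl acetal 9 (not isolated), via methoxy ortho-quinone methide 10 (not isolated)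
Conditions: (R)-TRIP [(R)-3,3'-bis(2,4,6-triisopropylphenyl)-1,1'-binaphthyl-2,2'-diyl hydrogen phosphate] (10 mol %), 7 (1.5 equiv), 8 (3 equiv), 5 Å MS, PhMe, 0 °C → rt
Reagents that add atoms: none
Why: Proposed new method: the acid turns 4 and 8 into acetal 9, the ortho hydroxyl expels methanol to give the methoxy ortho-quinone methide 10 (or its O-protonated oxocarbenium form paired with the chiral phosphate), and the electron-rich styrene 7 adds across it in an asynchronous inverse-demand oxa-(4+2) cycloaddition, its terminal CH2 bonding to C4 and its benzylic carbon to the quinone oxygen; the closest known reaction types are the acid-catalysed three-component synthesis of 2,4-cis-4-alkoxyflavans from salicylaldehydes, orthoformates and styrenes and the chiral phosphoric acid-catalysed cycloadditions of ortho-quinone methides with hydroxystyrenes, and the new element is their combination on an alkoxy-substituted quinone methide. Ring C closes as a six-membered ring by hetero-Diels-Alder cycloaddition or, in the stepwise limit, by 6-exo-trig attack of the ring A oxygen on the para-quinone methide left after C3–C4 bond formation. C2 is set under catalyst control, by the face of the styrene that the phosphate leaves open while it is hydrogen-bonded to the styrene hydroxyl and to the free ortho hydroxyl or quinone oxygen of 10. C4 follows from C2 under substrate control through the endo arrangement of the aryl group, which places aryl and methoxy cis and both equatorial; a trans epimer, should it form, is no loss because C4 becomes the carbonyl carbon. Regiochemistry is dictated by polarity, the nucleophilic CH2 going to the electrophilic methide carbon. Among the four alkenes only the styrene is conjugated to a para-hydroxyl donor, so the prenyl groups stay out, and the mirror symmetry of ring A makes both ortho hydroxyls deliver the same adduct. The acid is too weak to cyclise prenyl groups onto phenols or to cleave the aryl silyl ether, and the sieves take up methanol so that 10 keeps forming.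

Step 6
Reactants: 11 (2S,4S)-7-(tert-butyldimethylsilyloxy)-4-methoxy-6,8,3'-triprenylflavan-5,4'-diol
Product: 12 (2S,4S)-5,7,4'-tris(tert-butyldimethylsilyloxy)-4-methoxy-6,8,3'-triprenylflavan
Conditions: TBSCl (3 equiv), imidazole, DMAP (cat.), DMF, rt → 45 °C
Reagents that add atoms: tert-butyldimethylsilyl chloride, CC(C)(C)[Si](C)(C)Cl
Why: Silyl ether formation through the N-silylimidazolium; the open ring B phenol reacts first and the flanked C5 hydroxyl follows on warming, and the absence of a Lewis acidic silyl triflate spares the ionisable C4 methyl ether.

Step 7
Reactants: 12 (2S,4S)-5,7,4'-tris(tert-butyldimethylsilyloxy)-4-methoxy-6,8,3'-triprenylflavan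
Product: 13 (2S)-5,7,4'-tris(tert-butyldimethylsilyloxy)-6,8,3'-triprenylflavan-4-ol as a mixture of C4 epimers
Conditions: PPTS (cat.), THF/H2O (3:1), rt
Reagents that add atoms: water, O
Why: SN1 solvolysis of a benzylic ether that behaves like an acetal; the C4 cation is stabilised by O1 and O5 (ortho) and O7 (para), so a pyridinium salt suffices and water in large excess captures it, while aryl silyl ethers and prenyl groups tolerate this acidity, C2 is not involved and the C4 configuration is irrelevant.

Step 8
Reactants: 13 (2S)-5,7,4'-tris(tert-butyldimethylsilyloxy)-6,8,3'-triprenylflavan-4-ol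
Product: 14 (2S)-5,7,4'-tris(tert-butyldimethylsilyloxy)-6,8,3'-triprenylflavanone
Conditions: DMP (1.5 equiv), pyridine, CH2Cl2, 0 °C → rt
Reagents that add atoms: none
Why: Dess-Martin oxidation of a secondary benzylic alcohol under pyridine buffering; no free phenol is left for the iodine reagent to attack, trisubstituted alkenes are inert to it, and the medium is neither acidic nor basic enough to open the new β-aryloxy ketone at C2.

Step 9
Reactants: 14 (2S)-5,7,4'-tris(tert-butyldimethylsilyloxy)-6,8,3'-triprenylflavanone
Product: 15 (2S)-5,7,4'-trihydroxy-6,8,3'-triprenylflavanone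
Conditions: TBAF, AcOH (1:1, 4 equiv), THF, 0 °C → rt
Reagents that add atoms: none
Why: Fluoride-induced cleavage of the three aryl silyl ethers; acetic acid protonates each phenoxide as it forms, which suppresses the retro-oxa-Michael opening to the chalcone that would racemise C2, and no acid strong enough to cyclise a prenyl group onto a neighbouring phenol is present.

## Compound list

1 | 2,4,6-trihydroxybenzaldehyde | O=Cc1c(O)cc(O)cc1O | starting material
2 | prenyl bromide (1-bromo-3-methylbut-2-ene) | CC(C)=CCBr | starting material
3 | 2,4,6-trihydroxy-3,5-bis(3-methylbut-2-enyl)benzaldehyde | O=Cc1c(O)c(CC=C(C)C)c(O)c(CC=C(C)C)c1O | intermediate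
4 | 4-(tert-butyldimethylsilyloxy)-2,6-dihydroxy-3,5-bis(3-methylbut-2-enyl)benzaldehyde | O=Cc1c(O)c(CC=C(C)C)c(O[Si](C)(C)C(C)(C)C)c(CC=C(C)C)c1O | intermediate
5 | 4-hydroxybenzaldehyde | O=Cc1ccc(O)cc1 | starting material
6 | 4-hydroxy-3-(3-methylbut-2-enyl)benzaldehyde | O=Cc1ccc(O)c(CC=C(C)C)c1 | intermediate
7 | 2-(3-methylbut-2-enyl)-4-vinylphenol | C=Cc1ccc(O)c(CC=C(C)C)c1 | intermediate
8 | trimethyl orthoformate | COC(OC)OC | starting material
9 | 4-(tert-butyldimethylsilyloxy)-2,6-dihydroxy-3,5-bis(3-methylbut-2-enyl)benzaldehyde dimethyl acetal | COC(OC)c1c(O)c(CC=C(C)C)c(O[Si](C)(C)C(C)(C)C)c(CC=C(C)C)c1O | intermediate (not isolated)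
10 | 3-(tert-butyldimethylsilyloxy)-5-hydroxy-6-(methoxymethylidene)-2,4-bis(3-methylbut-2-enyl)cyclohexa-2,4-dien-1-one (methoxy ortho-quinone methide, alkene geometry not defined) | COC=C1C(=O)C(CC=C(C)C)=C(O[Si](C)(C)C(C)(C)C)C(CC=C(C)C)=C1O | intermediate (not isolated)
11 | (2S,4S)-7-(tert-butyldimethylsilyloxy)-4-methoxy-6,8,3'-triprenylflavan-5,4'-diol (2,4-cis) | CO[C@H]1C[C@@H](c2ccc(O)c(CC=C(C)C)c2)Oc2c(CC=C(C)C)c(O[Si](C)(C)C(C)(C)C)c(CC=C(C)C)c(O)c12 | intermediate
12 | (2S,4S)-5,7,4'-tris(tert-butyldimethylsilyloxy)-4-methoxy-6,8,3'-triprenylflavan | CO[C@H]1C[C@@H](c2ccc(O[Si](C)(C)C(C)(C)C)c(CC=C(C)C)c2)Oc2c(CC=C(C)C)c(O[Si](C)(C)C(C)(C)C)c(CC=C(C)C)c(O[Si](C)(C)C(C)(C)C)c12 | intermediate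
13 | (2S)-5,7,4'-tris(tert-butyldimethylsilyloxy)-6,8,3'-triprenylflavan-4-ol (both C4 epimers) | OC1C[C@@H](c2ccc(O[Si](C)(C)C(C)(C)C)c(CC=C(C)C)c2)Oc2c(CC=C(C)C)c(O[Si](C)(C)C(C)(C)C)c(CC=C(C)C)c(O[Si](C)(C)C(C)(C)C)c12 | intermediate
14 | (2S)-5,7,4'-tris(tert-butyldimethylsilyloxy)-6,8,3'-triprenylflavanone | O=C1C[C@@H](c2ccc(O[Si](C)(C)C(C)(C)C)c(CC=C(C)C)c2)Oc2c(CC=C(C)C)c(O[Si](C)(C)C(C)(C)C)c(CC=C(C)C)c(O[Si](C)(C)C(C)(C)C)c12 | intermediate
15 | (2S)-5,7,4'-trihydroxy-6,8,3'-triprenylflavanone | CC(C)=CCc1cc([C@@H]2CC(=O)c3c(O)c(CC=C(C)C)c(O)c(CC=C(C)C)c3O2)ccc1O | target

## Step count and risks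

Total step count: 9. Longest linear sequence: 7 steps (1, 2, 5, 6, 7, 8, 9; the branch 3, 4, 5 to 9 is equally long).

Step 5 (key step).
- What may go wrong: facial selectivity at C2 may be poor because the styrene hydroxyl that anchors the phosphate is remote from the reacting vinyl carbon. An unbound oxocarbenium ion may react in a background pathway. The C2–O1 bond of the adduct may ionise reversibly under the acid and erode the enantiomeric purity. The styrene may oligomerise.
- Fallback: setting out from 4, 7 and 8, the union would be run as the known racemic three-component flavan synthesis with an achiral acid of similar strength (diphenyl hydrogen phosphate, CH2Cl2, 5 Å sieves). This should give 11 together with its mirror image, (2R,4R)-7-(tert-butyldimethylsilyloxy)-4-methoxy-6,8,3'-triprenylflavan-5,4'-diol F1. Preparative chromatography on a chiral stationary phase (amylose tris(3,5-dimethylphenylcarbamate)) would separate the two, and the route is rejoined at 11.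

Step 7.
- What may go wrong: the C4 cation may lose a proton from C3 (elimination to the 3,4-alkene) faster than water captures it, and the crowded C5 silyl ether may be lost slowly.
- Fallback: setting out from 11, the exchange would be done before any further protection. The free C5 hydroxyl can expel methanol without added acid to give a neutral ortho-quinone methide, which water should capture quickly (MeCN/H2O near neutrality, gentle warming). This should give (2S)-7-(tert-butyldimethylsilyloxy)-6,8,3'-triprenylflavan-4,5,4'-triol F2. Activated MnO2 in CH2Cl2, a standard oxidant for ortho-hydroxybenzylic alcohols, would then give (2S)-7-(tert-butyldimethylsilyloxy)-5,4'-dihydroxy-6,8,3'-triprenylflavanone F3. Buffered fluoride (TBAF, AcOH) removes the single silyl ether, and the route is rejoined at 15.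

Step 1.
- What may go wrong: C-alkylation may stop at the monoprenyl stage or run on to geminal dialkylation with loss of aromaticity, and O-alkylation competes.
- Fallback: setting out from 1 and 2, the two non-chelated hydroxyls would first be O-alkylated (K2CO3, acetone) to 2-hydroxy-4,6-bis(3-methylbut-2-enyloxy)benzaldehyde F4. A clay-promoted O-to-C prenyl shift (montmorillonite K10, CH2Cl2) can deliver the two groups only to the two free ring carbons, and the route is rejoined at 3.

Step 9.
- What may go wrong: configuration at C2 may erode through reversible ring opening if phenoxide or enolate builds up, and the doubly flanked C7 silyl ether may cleave incompletely.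
- Fallback: setting out from 13, the silyl ethers would be removed while no ketone is present and hence no ring-opening pathway exists (TBAF, THF, 0 °C). This should give (2S)-6,8,3'-triprenylflavan-4,5,7,4'-tetrol F5, whose benzylic alcohol would then be oxidised chemoselectively with activated MnO2 in EtOAc, and the route is rejoined at 15.

## Further compounds

F1 | step 5 | (2R,4R)-7-(tert-butyldimethylsilyloxy)-4-methoxy-6,8,3'-triprenylflavan-5,4'-diol (enantiomer of 11) | CO[C@@H]1C[C@H](c2ccc(O)c(CC=C(C)C)c2)Oc2c(CC=C(C)C)c(O[Si](C)(C)C(C)(C)C)c(CC=C(C)C)c(O)c12
F2 | step 7 | (2S)-7-(tert-butyldimethylsilyloxy)-6,8,3'-triprenylflavan-4,5,4'-triol (both C4 epimers) | OC1C[C@@H](c2ccc(O)c(CC=C(C)C)c2)Oc2c(CC=C(C)C)c(O[Si](C)(C)C(C)(C)C)c(CC=C(C)C)c(O)c12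
F3 | step 7 | (2S)-7-(tert-butyldimethylsilyloxy)-5,4'-dihydroxy-6,8,3'-triprenylflavanone | O=C1C[C@@H](c2ccc(O)c(CC=C(C)C)c2)Oc2c(CC=C(C)C)c(O[Si](C)(C)C(C)(C)C)c(CC=C(C)C)c(O)c12
F4 | step 1 | 2-hydroxy-4,6-bis(3-methylbut-2-enyloxy)benzaldehyde | O=Cc1c(O)cc(OCC=C(C)C)cc1OCC=C(C)C
F5 | step 9 | (2S)-6,8,3'-triprenylflavan-4,5,7,4'-tetrol (both C4 epimers) | OC1C[C@@H](c2ccc(O)c(CC=C(C)C)c2)Oc2c(CC=C(C)C)c(O)c(CC=C(C)C)c(O)c12
A1 | alternative 1 | (2S)-5-hydroxy-6,8,3'-triprenyl-7,4'-bis(triisopropylsilyloxy)flavanone | O=C1C[C@@H](c2ccc(O[Si](C(C)C)(C(C)C)C(C)C)c(CC=C(C)C)c2)Oc2c(CC=C(C)C)c(O[Si](C(C)C)(C(C)C)C(C)C)c(CC=C(C)C)c(O)c12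
A2 | alternative 1 | (2S)-6-(2-diazo-5-methylhex-4-enoyl)-2-[3-(3-methylbut-2-enyl)-4-(triisopropylsilyloxy)phenyl]-2,3-dihydro-4H-pyran-4-one | CC(C)=CCC(=[N+]=[N-])C(=O)C1=CC(=O)C[C@@H](c2ccc(O[Si](C(C)C)(C(C)C)C(C)C)c(CC=C(C)C)c2)O1
A3 | alternative 1 | triisopropyl[(5-methylhex-4-en-1-yn-1-yl)oxy]silane | CC(C)=CCC#CO[Si](C(C)C)(C(C)C)C(C)C
A4 | alternative 2 | (2S)-5,7,4'-tris(methoxymethoxy)-6,8,3'-triprenylflavanone | O=C1C[C@@H](c2ccc(OCOC)c(CC=C(C)C)c2)Oc2c(CC=C(C)C)c(OCOC)c(CC=C(C)C)c(OCOC)c12
A5 | alternative 2 | 3,5-bis(methoxymethoxy)-4,6-bis(3-methylbut-2-enyl)-2-(trimethylsilyl)phenyl trifluoromethanesulfonate | COCOc1c(CC=C(C)C)c(OCOC)c([Si](C)(C)C)c(OS(=O)(=O)C(F)(F)F)c1CC=C(C)C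
A6 | alternative 2 | methyl (3S)-3-hydroxy-3-[4-(methoxymethoxy)-3-(3-methylbut-2-enyl)phenyl]propanoate | COC(=O)C[C@@H](c1ccc(OCOC)c(CC=C(C)C)c1)O
A7 | alternative 3 | (2S)-4'-(allyloxycarbonyloxy)-5,7-bis(tert-butyldimethylsilyloxy)-6,8,3'-triprenylflavanone | O=C1C[C@@H](c2ccc(OC(=O)OCC=C)c(CC=C(C)C)c2)Oc2c(CC=C(C)C)c(O[Si](C)(C)C(C)(C)C)c(CC=C(C)C)c(O[Si](C)(C)C(C)(C)C)c12
A8 | alternative 3 | (3S)-3-[4-(allyloxycarbonyloxy)-3-(3-methylbut-2-enyl)phenyl]-3-[3,5-bis(tert-butyldimethylsilyloxy)-2,4-bis(3-methylbut-2-enyl)phenoxy]propanoic acid | OC(=O)C[C@@H](c1ccc(OC(=O)OCC=C)c(CC=C(C)C)c1)Oc1cc(O[Si](C)(C)C(C)(C)C)c(CC=C(C)C)c(O[Si](C)(C)C(C)(C)C)c1CC=C(C)C
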